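**Retrosynthetic overview**
- Target ⇒ (7Z)-7,11(13)-diene lactone: both acetates (C13–O and C8–O) go on in one palladium-catalysed 1,4-diacetoxylation, which also sets C8 and places the olefin at C7=C11.
- Diene ⇒ 13-bromo-7(11)-ene butenolide (1,4-dehydrobromination) ⇒ α-methylene lactone (allylic bromination at H7 with transposition).
- α-Methylene lactone = 1β,10α-epoxyparthenolide ⇒ (−)-parthenolide (face-selective epoxidation of the 1(10)-olefin).
- Rings: the ten-membered carbocycle, the γ-lactone and the 4,5-oxirane (C4, C5, C6) come with parthenolide; the 1,10-oxirane is the only ring formed (first step); C8 is the last stereocentre set.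

Assumption: (−)-parthenolide, an isolated natural product sold in bulk by many suppliers, is taken as the commercial starting material; germacrane numbering (C1–C15) and the usual α/β convention are used throughout.

**Step 1**
Reactants: 1 (−)-parthenolide [(4R,5R,6S,7S)-4α,5β-epoxygermacra-1(10)E,11(13)-dien-12,6α-olide]
Product: 2 1β,10α-epoxyparthenolide [(1R,4R,5R,6S,7S,10R)-1β,10α;4α,5β-diepoxygermacr-11(13)-en-12,6α-olide]
Conditions: mCPBA (1.2 equiv), CH2Cl2, 0 °C
Reagents that add atoms: mCPBA (3-chloroperoxybenzoic acid), O=C(OO)c1cccc(Cl)c1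
Why: Prilezhaev epoxidation; the trisubstituted 1(10)-olefin is the only electron-rich alkene (the methylene lactone is inert to peracid) and is attacked on its exposed outer face in the crown conformer (C14 β, H1 α), giving the known 1β,10α-oxirane (1R,10R).

**Step 2**
Reactants: 2 1β,10α-epoxyparthenolide
Product: 3 13-bromo-1β,10α;4α,5β-diepoxygermacr-7(11)-en-12,6α-olide [(1R,4R,5R,6S,10R); BrCH2 on C11, tetrasubstituted C7=C11 butenolide]
Conditions: NBS (1.05 equiv), AIBN (5 mol %), PhCF3, 80 °C
Reagents that add atoms: NBS (N-bromosuccinimide), O=C1CCC(=O)N1Br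
Why: Wohl–Ziegler allylic bromination with allylic transposition; H7 is the only allylic (and a tertiary) hydrogen, and the 2-acyl allyl radical takes bromine at the unhindered C13 terminus to give the conjugated butenolide; no stereocentre is created (C7 becomes sp2), and any 7-bromo isomer would converge in step 3 through the same allylpalladium species.

**Step 3**
Reactants: 3 13-bromo-7(11)-ene butenolide
Product: 4 (7Z)-1β,10α;4α,5β-diepoxygermacra-7,11(13)-dien-12,6α-olide [(1R,4R,5R,6S,10R); s-cis-locked 3-methylene-4-alkylidene butanolide, C6 and C9 cis on C7=C8]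
Conditions: Pd(PPh3)4 (5 mol %), NaHCO3 (2 equiv), THF, 45 °C; crude diene used at once
Reagents that add atoms: none
Why: Tsuji–Trost-type 1,4-elimination; zerovalent palladium ionises the activated allylic bromide and β-hydride loss from C8 of the allylpalladium bromide gives the cross-conjugated diene, bicarbonate being too weak to touch the γ-acidic H6; the ring accepts only the 7Z olefin (as in furanodiene-type germacranes) and no stereocentre is created.

**Step 4**
Reactants: 4 (7Z)-7,11(13)-diene lactone
Product: 5 (1R,4R,5R,6S,8S,10R)-8α,13-diacetoxy-1β,10α;4α,5β-diepoxygermacr-7(11)-en-12,6α-olide (target)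
Conditions: Pd(OAc)2 (5 mol %), LiCl (20 mol %), LiOAc (3 equiv), p-benzoquinone (20 mol %), MnO2 (1.3 equiv), AcOH/acetone 1:4, 25 °C
Reagents that add atoms: acetic acid, CC(=O)O (delivered as acetate; LiOAc, [Li+].CC(=O)[O-], is its buffer form)
Why: Proposed new method: chloride-controlled palladium/benzoquinone 1,4-diacetoxylation (closest known reaction: Bäckvall 1,4-diacetoxylation of simple 1,3-dienes) applied to a 2-acyl, s-cis-locked exocyclic diene, where divalent palladium binds the convex β-face (side of H6; the α-face carries the C5→C10 loop), acetate adds to C13 anti to palladium to give a 1-acyl π-allyl (C11–C7–C8, C9 syn), and with chloride blocking inner-sphere delivery the second acetate attacks C8 anti to palladium from the α-face, distal to the carbonyl so the conjugated butenolide is restored, setting 8S (8α-OAc); benzoquinone/MnO2 returns zerovalent palladium to the divalent state. This facial model is reasoned from the ring geometry, not calculated.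

**Compound list**
1 | (−)-parthenolide, (4R,5R,6S,7S)-4α,5β-epoxygermacra-1(10)E,11(13)-dien-12,6α-olide | C=C1[C@@H]2CC/C(C)=C/CC[C@@]3(C)O[C@@H]3[C@H]2OC1=O | starting material
2 | 1β,10α-epoxyparthenolide, (1R,4R,5R,6S,7S,10R)-1β,10α;4α,5β-diepoxygermacr-11(13)-en-12,6α-olide | C=C1[C@@H]2CC[C@@]3(C)O[C@@H]3CC[C@@]3(C)O[C@@H]3[C@H]2OC1=O | intermediate
3 | (1R,4R,5R,6S,10R)-13-bromo-1β,10α;4α,5β-diepoxygermacr-7(11)-en-12,6α-olide | BrCC1=C2CC[C@@]3(C)O[C@@H]3CC[C@@]3(C)O[C@@H]3[C@H]2OC1=O | intermediate
4 | (1R,4R,5R,6S,10R,7Z)-1β,10α;4α,5β-diepoxygermacra-7,11(13)-dien-12,6α-olide | C=C1/C2=C/C[C@@]3(C)O[C@@H]3CC[C@@]3(C)O[C@@H]3[C@H]2OC1=O | intermediate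
5 | (1R,4R,5R,6S,8S,10R)-8α,13-diacetoxy-1β,10α;4α,5β-diepoxygermacr-7(11)-en-12,6α-olide | CC(=O)OCC1=C2[C@@H](OC(C)=O)C[C@@]3(C)O[C@@H]3CC[C@@]3(C)O[C@@H]3[C@H]2OC1=O | target

**Totals**
Total step count: 4. Longest linear sequence: 4 steps (1 → 2 → 3 → 4 → 5).

**Steps most likely to fail, with fallbacks**

Step 2 (allylic bromination). Risks are over-bromination of 3 at C6 or C8, bromine radical addition to the acrylate, and epoxide opening by traces of HBr. The fallback sets out from 2 and comes back at 3. OsO4 (cat.)/NMO dihydroxylates the methylene lactone from the α-face (anti to C8) to the 11α,13-diol F1. Appel bromination (CBr4, PPh3) of the primary hydroxyl gives the 13-bromo-11α-alcohol F2. Burgess syn-dehydration through H7α, which is syn to the 11α-hydroxyl, then gives 3.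

Step 3 (palladium-mediated 1,4-elimination). Risks are β-hydride loss toward C6, ionisation of the allylic lactone C6–O bond of 4 by zerovalent palladium, and Diels–Alder dimerisation of the diene. The fallback sets out from 3 and comes back at 4. PhSeNa (from PhSeSePh and NaBH4) displaces bromide to give the allyl selenide, 13-phenylselanyl butenolide F3. H2O2/pyridine forms the selenoxide, whose [2,3]-shift (oxygen delivered on the open β-face) and hydrolysis give the tertiary allylic alcohol, 7β-hydroxy methylene lactone F4. POCl3/pyridine anti-dehydration then gives 4, because the only hydrogen that can stand anti to the 7β-oxygen is on C8 (the single hydrogen on C6 is on the β-face).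

Step 4 (the proposed new step). Risks are weak binding of the electron-poor diene to divalent palladium, cycloaddition of the diene with benzoquinone or with itself, acetolysis of the oxiranes, and a C8 facial preference that rests on a model (chloride-free conditions would reverse the sense of the second C–O bond formation). The fallback uses known chemistry, sets out from 4 and comes back at 5. mCPBA epoxidises the electron-richer C7=C8 bond on the open β-face to the vinyl oxirane, 7β,8β-epoxide F5. Pd(PPh3)4/AcOH opens it in the Tsuji–Trost 1,4-sense (acetate to C13, C8–O bond untouched) to the 13-acetoxy-8β-alcohol F6. Mitsunobu esterification (PPh3, DIAD, AcOH) inverts C8 and gives 5.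

**Further compounds**
F1 | step 2 | 11α,13-dihydroxy-1β,10α;4α,5β-diepoxygermacran-12,6α-olide | OC[C@]1(O)[C@@H]2CC[C@@]3(C)O[C@@H]3CC[C@@]3(C)O[C@@H]3[C@H]2OC1=O
F2 | step 2 | 13-bromo-11α-hydroxy-1β,10α;4α,5β-diepoxygermacran-12,6α-olide | BrC[C@]1(O)[C@@H]2CC[C@@]3(C)O[C@@H]3CC[C@@]3(C)O[C@@H]3[C@H]2OC1=O
F3 | step 3 | 13-(phenylselanyl)-1β,10α;4α,5β-diepoxygermacr-7(11)-en-12,6α-olide | c1ccccc1[Se]CC1=C2CC[C@@]3(C)O[C@@H]3CC[C@@]3(C)O[C@@H]3[C@H]2OC1=O
F4 | step 3 | 7β-hydroxy-1β,10α;4α,5β-diepoxygermacr-11(13)-en-12,6α-olide | C=C1[C@@]2(O)CC[C@@]3(C)O[C@@H]3CC[C@@]3(C)O[C@@H]3[C@H]2OC1=O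
F5 | step 4 | 1β,10α;4α,5β;7β,8β-triepoxygermacr-11(13)-en-12,6α-olide | C=C1[C@@]2(O3)[C@H]3C[C@@]3(C)O[C@@H]3CC[C@@]3(C)O[C@@H]3[C@H]2OC1=O
F6 | step 4 | 13-acetoxy-8β-hydroxy-1β,10α;4α,5β-diepoxygermacr-7(11)-en-12,6α-olide | CC(=O)OCC1=C2[C@H](O)C[C@@]3(C)O[C@@H]3CC[C@@]3(C)O[C@@H]3[C@H]2OC1=O
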